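Compound numbers refer to the list after the steps. Ring A atoms keep the chromene locants of the target (C4a, C5, C6, C7, C8, C8a) in every intermediate.

## Analysis of the target

Target 38 is a 3,4,7,8-tetrahydro-2H-chromene-4,7-dione. Ring C is a 2,3-dimethyl-2,3-dihydro-4-pyranone (O1, C2, C3, C4, C4a, C8a), and ring A (C4a, C5, C6, C7, C8, C8a) is a phloroglucinol that cannot aromatize because C8 is quaternary. There are six stereocenters in four isolated groups: cis C2/C3 (2R,3S), the quaternary C8 (R) carrying a prenyl and a cyclobutylmethyl group, C3′ (S) of the hexanoic acid chain on C6, and the cis-1,3-disubstituted cyclobutane (1S,3R). No group can relay its configuration to another, so each must be set or imported on its own. C8 is the hard one, because its two carbon substituents are both CH2R groups of similar size. The sensitive groups are the chelated C5 enol with the C4 and C7 carbonyls, C3–H next to the C4 ketone (epimerization and β-elimination of O1 under base), the isopropenylcyclobutane and prenyl groups (protonation leads to cyclobutylcarbinyl ring expansion or closure onto an enol oxygen), and the free acid, which can lactonize onto O5 or O7. Strong acid and strong base are therefore both excluded late in the route. The strategy rests on the three differentiated oxygens of ring A: a C7 ketone next to the quaternary C8, a C5 enol, and a C8a enol ether, with the alkyl chain on C6 next to the ketone. That is the pattern of a cyclohexa-2,4-dienone formed when a vinylketene from a 3-alkoxy-4,4-dialkylcyclobutenone takes up an ynol ether and the resulting dienylketene closes between C7 and C8.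

## Retrosynthetic reasoning

**38 ⇒ 36.** The last bond cut is the O–C(CH3)3 bond of tert-butyl ester 36. A tert-butyl ester is the one simple ester that survives the organolithium chemistry of the ynol ether synthesis, the heat of the annulation and the chromium coupling. The forward step has to remove it without protic acid, because of the two acid-labile alkenes.

**36 ⇒ 34 (through 35).** Ring C is opened at O1–C8a. In the forward sense the freed C2 hydroxyl adds to C8a and the ethoxy group leaves. C8a is the only ring carbon that carries a leaving group, so the ethoxy label decides the regiochemistry, not a competition between the C5 and C8a oxygens. No bond to C2 or C3 is broken, so the cis relationship is simply carried in.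

**34 ⇒ 33 ⇒ 32 + 27; 32 ⇒ 31.** The C4–C4a bond is cut. An O-to-C acyl shift onto C4a was weighed and set aside. While C8a remains an enol ether, C4a is the β-carbon of that enol ether and not the central carbon of a 1,3-dicarbonyl, so the acyl-transfer catalysis that works for cyclic 1,3-diones has no basis here. Hydrolyzing the enol ether to gain that reactivity would erase the C8a label. C4a is instead turned into a carbon–metal bond: iodide 32 is coupled with aldehyde 27 under chromium mediation to give carbinol 33, which is oxidized to 34. Iodide 32 comes from 31 by electrophilic substitution of its only vinylic hydrogen.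

**31 ⇒ 11 + 21 (key disconnection).** Ring A is cut at C7–C6, C5–C4a and C8–C7. The C7 carbonyl, C8, C8a (with its ethoxy group) and C4a come from cyclobutenone 11; C6 with its chain and C5 with its silyloxy group come from ynol ether 21. One thermal operation must open 11 to vinylketene 28, add 21 with the correct orientation, and close dienylketene 30 between C7 and C8. Ring A arrives fully substituted and with three distinguishable oxygens. The cost is that C8 is set in a pericyclic closure with little bias.

**11 ⇒ 7 + 8; 7 ⇒ 5 + 6; 5 ⇒ 4 ⇒ 3 ⇒ 2 ⇒ 1.** The cyclobutenone is cut across its two ring bonds into dialkylketene 10 (from acid 7) and ethoxyacetylene 8. Acid 7 is cut at its α-carbon into iodide 5 and acid 6. The α-stereocenter of 7 is of no concern because it becomes trigonal in 10. Iodide 5 is traced through 4, 3 and 2 to verbenone 1, whose bicycle already holds both cyclobutane stereocenters in the cis relationship.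

**21 ⇒ 18 ⇒ 17 ⇒ 16 ⇒ 14 + 15; 14 ⇒ 12 + 13.** The ynol ether is cut between its two alkyne carbons. Ester-to-ynolate homologation inserts one carbon, so the five-carbon chain of 21 must come from the four-carbon succinate 18 and not from a five-carbon diacid. Its methyl ester is homologated and its tert-butyl ester is the spectator. The stereocenter of 18 is set by auxiliary-controlled alkylation of imide 14 with bromoacetate 15.

**27 ⇒ 26 ⇒ 25 ⇒ 24 ⇒ 22 + 23.** The C2–C3 bond of the future ring C is cut in an auxiliary-controlled syn aldol disconnection between imide 22 and acetaldehyde 23. This delivers both ring C stereocenters in one step, independently of everything else.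

## Alternatives that were turned down

**Alternative 1:** The cyclobutane is cut across the C(CH3)2–CH bond and the opposite ring bond to CH2. In the forward step amide A2, as whichever enantiomer leads to the 3R product, is activated to its keteniminium ion, which adds across the terminal alkene of allyl ether A3 in a [2+2] cycloaddition; hydrolysis gives cyclobutanone A1.
- For: it is a de novo entry that does not depend on the optical purity of a terpene, either enantiomer is available, and the regiochemistry of such additions to monosubstituted alkenes is dependable. On enantiomeric purity it is stronger than the chosen route, which needs 1 of high purity.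
- Against: A1 holds only one of the two ring stereocenters. The isopropenyl group must still be attached at the carbonyl carbon, and the cis relationship set in a separate step with only the silyloxymethyl group to distinguish the faces. Auxiliary control over an unactivated alkene is not expected to be complete.
- Comparison: the chosen route reaches 4 from 1 in three steps with cis geometry guaranteed by the bicycle. Alternative 1 spends its key step on the side chain and leaves ring A and C8 untouched.

**Alternative 2:** The C(CH3)2–CH ring bond is cut back to the acyclic monoterpene ester A5. Protonation of its isopropenyl group gives a tertiary cation, the inner carbon of the trisubstituted alkene attacks it in a 4-exo closure, and loss of a methyl proton gives A4.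
- For: one step, all ten carbons already in place, and it probably mirrors the biosynthesis. On step count it beats the chosen route (one step against three from 1 to 4).
- Against: closure of a strained four-membered ring from a tertiary cation is reversible and competes with faster exits. These are loss of the proton at the adjacent stereocenter (which erases it), six-membered closure after protonation of the other alkene, and hydride shifts. The cis/trans relationship is not controlled, and the product is as acid-sensitive as the starting material.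
- Comparison: without an enzyme template the outcome is not reliable. The chosen route offers a stereochemically certain cyclobutane, and alternative 2 also leaves ring A unaddressed.

**Alternative 3:** Ring C is cut across C2–C3 and O1–C8a into diene A7, whose oxygenated terminus is bonded to a pre-formed quaternary C8, and acetaldehyde (23). An endo [4+2] addition under a chiral Lewis acid of the (salen)CrCl type (trivalent chromium), then acid-induced loss of the methoxy group, gives dihydropyranone A6.
- For: cis C2/C3 is set catalytically, ring C closes without a leaving-group exchange, and no acylation at C4a is needed at that stage. On this point it is stronger than the chosen route, which spends four auxiliary-based steps on 27.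
- Against: the diene terminus is fully substituted and attached to a quaternary carbon, so the reactive conformer and the endo approach are crowded. C8 would have to be enantiopure beforehand, and the plan contains no way to achieve that for two CH2R groups. Ring A must then be built around A6 in several base-mediated steps on a compound whose C3–H and O1 are base-labile.
- Comparison: the chosen annulation makes ring A with all its substituents in one operation from two fragments of similar size, and keeps the epimerizable pyranone out of the synthesis until the second-to-last step. Both routes share the C8 problem.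

Key step: step 16

Remark: 5-methylhex-4-enoic acid 6 and ethoxyacetylene 8 (as a hexane solution) are taken as catalogue compounds, and commercial 1 is taken to be of high enantiomeric purity.
Remark: the stereocenters at C2 of 7 and C4 of 11 are left undefined on purpose, because both carbons become trigonal (in 10 and 28) before C8 is set.

## Route

Step 1
Reactants: 1 (1R,5R)-(+)-verbenone
Product: 2 (1R,3S)-3-acetyl-2,2-dimethylcyclobutane-1-carboxylic acid (cis-pinononic acid)
Conditions: RuCl3·xH2O (2 mol%), NaIO4 (4.2 equiv), CCl4/MeCN/H2O, rt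
Reagents that add atoms: sodium periodate, [Na+].[O-]I(=O)(=O)=O; water, O
Why: Ruthenium tetroxide oxidative cleavage of the enone C=C; the α-keto acid first formed loses CO2, and both ring stereocenters of 1 are untouched, so acetyl and carboxyl end up cis.

Step 2
Reactants: 2 (1R,3S)-3-acetyl-2,2-dimethylcyclobutane-1-carboxylic acid
Product: 3 (1R,3R)-2,2-dimethyl-3-(prop-1-en-2-yl)cyclobutane-1-carboxylic acid
Conditions: Ph3PCH3Br (2.6 equiv), KOtBu (3.6 equiv), THF, 0 °C to rt; aq. citric acid work-up
Reagents that add atoms: methyltriphenylphosphonium bromide, C[P+](c1ccccc1)(c1ccccc1)c1ccccc1.[Br-]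
Why: Wittig methylenation of the methyl ketone with the carboxylate as an inert spectator; enolization toward the ring carbon would create an exocyclic double bond on a cyclobutane, so the cis configuration should hold.

Step 3
Reactants: 3 (1R,3R)-2,2-dimethyl-3-(prop-1-en-2-yl)cyclobutane-1-carboxylic acid
Product: 4 [(1R,3R)-2,2-dimethyl-3-(prop-1-en-2-yl)cyclobutyl]methanol
Conditions: LiAlH4, THF, 0 °C to rt; Fieser work-up
Reagents that add atoms: none
Why: Hydride reduction of the acid to the primary alcohol; the isolated alkene is inert.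

Step 4
Reactants: 4 [(1R,3R)-2,2-dimethyl-3-(prop-1-en-2-yl)cyclobutyl]methanol
Product: 5 (1R,3R)-1-(iodomethyl)-2,2-dimethyl-3-(prop-1-en-2-yl)cyclobutane
Conditions: I2, PPh3, imidazole, CH2Cl2, 0 °C to rt
Reagents that add atoms: iodine, II
Why: Appel-type iodination by SN2 at the primary carbon; no cyclobutylcarbinyl cation is formed, so ring expansion is not expected.

Step 5
Reactants: 5 (1R,3R)-1-(iodomethyl)-2,2-dimethyl-3-(prop-1-en-2-yl)cyclobutane; 6 5-methylhex-4-enoic acid
Product: 7 2-{[(1S,3R)-2,2-dimethyl-3-(prop-1-en-2-yl)cyclobutyl]methyl}-5-methylhex-4-enoic acid (both C2 epimers)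
Conditions: 6 (1.5 equiv), LiN(iPr)2 (3.1 equiv), THF, 0 °C to rt; DMPU; then 5, 0 °C to rt; dilute citric acid
Reagents that add atoms: none
Why: Alkylation of a carboxylic acid dianion with a primary iodide; the new α-stereocenter is irrelevant because it becomes the ketene carbon.

Step 6
Reactants: 7 2-{[(1S,3R)-2,2-dimethyl-3-(prop-1-en-2-yl)cyclobutyl]methyl}-5-methylhex-4-enoic acid; 8 ethoxyacetylene
Product: 11 4-{[(1S,3R)-2,2-dimethyl-3-(prop-1-en-2-yl)cyclobutyl]methyl}-3-ethoxy-4-(3-methylbut-2-en-1-yl)cyclobut-2-en-1-one (both C4 epimers), via acid chloride 9 (not isolated), via dialkylketene 10 (not isolated)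
Conditions: 1-chloro-N,N,2-trimethylprop-1-en-1-amine, CH2Cl2, 0 °C to rt; then 8 (3 equiv), Et3N (2 equiv), CH2Cl2/hexanes, rt to 40 °C, closed vessel
Reagents that add atoms: none
Why: The chloroenamine makes 9 without releasing HCl; dehydrochlorination gives 10, which adds 8 in a ketene–alkoxyalkyne [2+2] cycloaddition with the nucleophilic terminal alkyne carbon bonding to the ketene carbonyl carbon, so the ethoxy group ends at C3.

Step 7
Reactants: 12 (4R)-4-benzyl-1,3-oxazolidin-2-one; 13 pentanoyl chloride
Product: 14 (4R)-4-benzyl-3-pentanoyl-1,3-oxazolidin-2-one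
Conditions: n-BuLi, THF, −78 °C; then 13, −78 to 0 °C
Reagents that add atoms: none
Why: N-acylation of the lithiated oxazolidinone.

Step 8
Reactants: 14 (4R)-4-benzyl-3-pentanoyl-1,3-oxazolidin-2-one; 15 tert-butyl bromoacetate
Product: 16 tert-butyl (3S)-3-{[(4R)-4-benzyl-2-oxo-1,3-oxazolidin-3-yl]carbonyl}hexanoate
Conditions: NaN(SiMe3)2, THF, −78 °C; then 15, −78 to −30 °C
Reagents that add atoms: none
Why: Evans alkylation; the chelated Z-enolate is shielded on one face by the (4R)-benzyl group, so 15 should add to the other face and give the (S) center.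

Step 9
Reactants: 16 tert-butyl (3S)-3-{[(4R)-4-benzyl-2-oxo-1,3-oxazolidin-3-yl]carbonyl}hexanoate
Product: 17 (2S)-2-[2-(tert-butoxy)-2-oxoethyl]pentanoic acid
Conditions: LiOH, H2O2, THF/H2O, 0 °C; Na2SO3; cold 1 M HCl to pH 3
Reagents that add atoms: hydrogen peroxide, OO
Why: Hydroperoxide attacks the exocyclic imide carbonyl selectively, the auxiliary is recovered, and the tert-butyl ester and the stereocenter are not touched.

Step 10
Reactants: 17 (2S)-2-[2-(tert-butoxy)-2-oxoethyl]pentanoic acid
Product: 18 4-tert-butyl 1-methyl (2S)-2-propylbutanedioate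
Conditions: Me3SiCHN2, MeOH/toluene, 0 °C to rt
Reagents that add atoms: trimethylsilyldiazomethane, C[Si](C)(C)C=[N+]=[N-]
Why: Neutral methyl esterification that cannot epimerize the α-center; it provides the more electrophilic of the two esters for step 11.

Step 11
Reactants: 18 4-tert-butyl 1-methyl (2S)-2-propylbutanedioate
Product: 21 tert-butyl (3S)-3-propyl-5-[tri(propan-2-yl)silyloxy]pent-4-ynoate, via dibromo enolate 19 (not isolated), via lithium ynolate 20 (not isolated)
Conditions: CH2Br2, lithium 2,2,6,6-tetramethylpiperidide, THF, −78 °C; LiN(SiMe3)2, −78 to −20 °C; n-BuLi, −78 to 0 °C; iPr3SiCl, −78 °C to rt; aq. NaHCO3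
Reagents that add atoms: dibromomethane, BrCBr; chlorotriisopropylsilane, CC(C)[Si](Cl)(C(C)C)C(C)C
Why: Kowalski ester-to-ynolate homologation; LiCHBr2 should add only to the methyl ester (the tert-butyl ester is far less electrophilic and is carried as its lithium enolate), bromine–lithium exchange in 19 triggers a 1,2-shift of the stereogenic carbon with retention to give 20, and the bulky chlorosilane traps 20 on oxygen.

Step 12
Reactants: 22 (4S)-4-benzyl-3-propanoyl-1,3-oxazolidin-2-one; 23 acetaldehyde
Product: 24 (4S)-4-benzyl-3-[(2S,3R)-3-hydroxy-2-methylbutanoyl]-1,3-oxazolidin-2-one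
Conditions: Bu2BOTf, iPr2NEt, CH2Cl2, 0 °C; then 23, −78 to 0 °C; pH 7 buffer, MeOH, H2O2
Reagents that add atoms: none
Why: Evans syn aldol; the Z-boron enolate reacts through a chair transition state on the face away from the benzyl group, which sets both centers as syn (2S,3R).

Step 13
Reactants: 24 (4S)-4-benzyl-3-[(2S,3R)-3-hydroxy-2-methylbutanoyl]-1,3-oxazolidin-2-one
Product: 25 (4S)-4-benzyl-3-[(2S,3R)-2-methyl-3-(triethylsilyloxy)butanoyl]-1,3-oxazolidin-2-one
Conditions: Et3SiOTf, 2,6-lutidine, CH2Cl2, −78 to 0 °C
Reagents that add atoms: triethylsilyl trifluoromethanesulfonate, CC[Si](CC)(CC)OS(=O)(=O)C(F)(F)F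
Why: Silylation of the secondary alcohol prevents retro-aldol cleavage; the group is chosen so that fluoride removes it together with the enol silyl ether in step 20.

Step 14
Reactants: 25 (4S)-4-benzyl-3-[(2S,3R)-2-methyl-3-(triethylsilyloxy)butanoyl]-1,3-oxazolidin-2-one
Product: 26 (2R,3R)-2-methyl-3-(triethylsilyloxy)butan-1-ol
Conditions: LiBH4, MeOH (1 equiv), Et2O, 0 °C
Reagents that add atoms: none
Why: Reductive removal of the auxiliary at the exocyclic carbonyl; the descriptor at C2 changes only because of priorities.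

Step 15
Reactants: 26 (2R,3R)-2-methyl-3-(triethylsilyloxy)butan-1-ol
Product: 27 (2S,3R)-2-methyl-3-(triethylsilyloxy)butanal
Conditions: Dess–Martin periodinane, NaHCO3, CH2Cl2, 0 °C to rt; used at once
Reagents that add atoms: none
Why: Buffered Dess–Martin oxidation gives the α-branched aldehyde without epimerization.

Step 16
Reactants: 11 4-{[(1S,3R)-2,2-dimethyl-3-(prop-1-en-2-yl)cyclobutyl]methyl}-3-ethoxy-4-(3-methylbut-2-en-1-yl)cyclobut-2-en-1-one; 21 tert-butyl (3S)-3-propyl-5-[tri(propan-2-yl)silyloxy]pent-4-ynoate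
Product: 31 tert-butyl (3S)-3-[(5R)-5-{[(1S,3R)-2,2-dimethyl-3-(prop-1-en-2-yl)cyclobutyl]methyl}-4-ethoxy-5-(3-methylbut-2-en-1-yl)-6-oxo-2-[tri(propan-2-yl)silyloxy]cyclohexa-1,3-dien-1-yl]hexanoate (ring A dienone; C8 R), via vinylketene 28 (not isolated), via vinylcyclobutenone 29 (not isolated), via dienylketene 30 (not isolated)
Conditions: 21 (1.4 equiv), toluene (0.5 M), 110 °C, sealed tube, argon, dark; chromatographic separation of the C8 epimers
Reagents that add atoms: none
Why: Heating opens 11 by 4π electrocyclic cleavage of its C1–C4 bond to vinylketene 28, and the alkyne of 21 adds to the ketene C=C in a [2+2] cycloaddition with its carbon remote from oxygen bonding to the ketene carbonyl carbon, which gives 29 with the alkyl chain next to C=O and the silyloxy carbon next to the former C2–H. A second 4π opening gives dienylketene 30, and a thermal disrotatory 6π electrocyclization, the only ring closure that persists, joins the ketene carbon C7 to the dialkylated terminus C8 and forms the six-membered carbocycle; because C8 has no hydrogen the product cannot become a phenol and stays as the cyclohexa-2,4-dienone. The closest known reaction is the Danheiser annulation of cyclobutenones with siloxyalkynes in its variant with 4,4-disubstituted cyclobutenones, and 3-alkoxycyclobutenones are known to open to vinylketenes at this temperature. The step needs regioselectivity in the [2+2], which the polarization of the ynol ether (nucleophilic at the alkyl-bearing carbon) and of the ketene (electrophilic at the carbonyl carbon) secures, and chemoselectivity for the ynol ether over the three isolated alkenes, which its much higher nucleophilicity secures. The new stereocenter C8 is fixed by the face of the C8 terminus that bonds to C7, that is, by the helical sense of 30. Only the C3′ stereocenter on C6 next to the ketene carbon and the remote cyclobutane can bias this, so both C8 epimers are expected and 31 has to be separated here or, failing that, at 36. The geometry of the enol ether double bond of 28 is also uncontrolled, but it is immaterial because either isomer can close on either face.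

Step 17
Reactants: 31 ring A dienone (C8 R)
Product: 32 tert-butyl (3S)-3-[(5R)-5-{[(1S,3R)-2,2-dimethyl-3-(prop-1-en-2-yl)cyclobutyl]methyl}-4-ethoxy-3-iodo-5-(3-methylbut-2-en-1-yl)-6-oxo-2-[tri(propan-2-yl)silyloxy]cyclohexa-1,3-dien-1-yl]hexanoate
Conditions: N-iodosuccinimide (1.05 equiv), NaHCO3, CH2Cl2, −40 to 0 °C, dark
Reagents that add atoms: N-iodosuccinimide, O=C1CCC(=O)N1I
Why: Electrophilic iodination of an enol ether β-carbon, as known for the α-position of β-alkoxy enones; C4a is the only vinylic C–H, and attack there gives an oxocarbenium ion at C8a that loses the C4a proton, whereas attack at the fully substituted and doubly flanked C6 cannot end in proton loss and should revert.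

Step 18
Reactants: 32 C4a iodide; 27 (2S,3R)-2-methyl-3-(triethylsilyloxy)butanal
Product: 33 tert-butyl (3S)-3-[(5R)-5-{[(1S,3R)-2,2-dimethyl-3-(prop-1-en-2-yl)cyclobutyl]methyl}-4-ethoxy-3-[(2R,3R)-1-hydroxy-2-methyl-3-(triethylsilyloxy)butyl]-5-(3-methylbut-2-en-1-yl)-6-oxo-2-[tri(propan-2-yl)silyloxy]cyclohexa-1,3-dien-1-yl]hexanoate (both carbinol epimers)
Conditions: CrCl2 (8 equiv), NiCl2 (2 mol%), 27 (2.5 equiv), degassed DMSO, rt; aq. NH4Cl
Reagents that add atoms: none
Why: Nozaki–Hiyama–Kishi coupling; zerovalent nickel inserts into the C–I bond and the alkenylchromium species (trivalent chromium) adds only to the aldehyde, leaving the C7 ketone, the ester and both silyl ethers alone. The carbinol center is uncontrolled and is removed in step 19, and the non-basic medium preserves the α-center of 27.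

Step 19
Reactants: 33 C4 carbinol (both epimers)
Product: 34 tert-butyl (3S)-3-[(5R)-5-{[(1S,3R)-2,2-dimethyl-3-(prop-1-en-2-yl)cyclobutyl]methyl}-4-ethoxy-3-[(2S,3R)-2-methyl-3-(triethylsilyloxy)butanoyl]-5-(3-methylbut-2-en-1-yl)-6-oxo-2-[tri(propan-2-yl)silyloxy]cyclohexa-1,3-dien-1-yl]hexanoate
Conditions: Dess–Martin periodinane, NaHCO3, CH2Cl2, 0 °C
Reagents that add atoms: none
Why: Buffered Dess–Martin oxidation of the hindered allylic alcohol to the C4 ketone; the buffer keeps acetic acid away from the ionizable carbinol and from the C3 center.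

Step 20
Reactants: 34 C4 ketone
Product: 36 tert-butyl (3S)-3-[(2R,3S,8R)-8-{[(1S,3R)-2,2-dimethyl-3-(prop-1-en-2-yl)cyclobutyl]methyl}-5-hydroxy-2,3-dimethyl-8-(3-methylbut-2-en-1-yl)-4,7-dioxo-3,4,7,8-tetrahydro-2H-chromen-6-yl]hexanoate, via hydroxy enol 35 (not isolated)
Conditions: HF·pyridine, pyridine, THF, 0 °C to rt; then PPTS (10 mol%), toluene, 50 °C
Reagents that add atoms: none
Why: Fluoride cleaves the triethylsilyl ether and the enol silyl ether; the freed C2 hydroxyl then adds to C8a and the ethoxy group leaves (6-endo addition–elimination, the reaction that converts β-hydroxy β′-alkoxy enones into 2,3-dihydro-4-pyranones). C8a is the β-carbon of an alkoxymethylene dicarbonyl unit and carries the only leaving group, while O5 is held in the chelated enol, so closure should go to O8a. No bond to C2 or C3 is broken, so the cis (2R,3S) arrangement of 27 is retained.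

Step 21
Reactants: 36 tert-butyl ester of the target
Product: 38 (3S)-3-[(2R,3S,8R)-8-{[(1S,3R)-2,2-dimethyl-3-(prop-1-en-2-yl)cyclobutyl]methyl}-5-hydroxy-2,3-dimethyl-8-(3-methylbut-2-en-1-yl)-4,7-dioxo-3,4,7,8-tetrahydro-2H-chromen-6-yl]hexanoic acid (CNP0364345.1), via bis-silyl derivative 37 (not isolated)
Conditions: Me3SiOTf (4 equiv), 2,6-lutidine (6 equiv), CH2Cl2, −20 to 0 °C; then aq. NaH2PO4 (pH 5), THF, 0 °C
Reagents that add atoms: none
Why: Silyl triflate-mediated tert-butyl ester cleavage; O-silylation of the ester releases the tert-butyl cation as 2-methylpropene with lutidine taking the proton, so no protic acid reaches the isopropenylcyclobutane or the prenyl group, and the silyl ester and C5 silyl ether of 37 hydrolyze in the buffer.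

## Compound list

1 | (1R,5R)-(+)-verbenone, (1R,5R)-4,6,6-trimethylbicyclo[3.1.1]hept-3-en-2-one | CC1=CC(=O)[C@@H]2C[C@H]1C2(C)C | starting material
2 | (1R,3S)-3-acetyl-2,2-dimethylcyclobutane-1-carboxylic acid (cis) | CC(=O)[C@H]1C[C@@H](C(=O)O)C1(C)C | intermediate
3 | (1R,3R)-2,2-dimethyl-3-(prop-1-en-2-yl)cyclobutane-1-carboxylic acid (cis) | C=C(C)[C@H]1C[C@@H](C(=O)O)C1(C)C | intermediate
4 | [(1R,3R)-2,2-dimethyl-3-(prop-1-en-2-yl)cyclobutyl]methanol (cis) | C=C(C)[C@H]1C[C@@H](CO)C1(C)C | intermediate
5 | (1R,3R)-1-(iodomethyl)-2,2-dimethyl-3-(prop-1-en-2-yl)cyclobutane (cis) | C=C(C)[C@H]1C[C@@H](CI)C1(C)C | intermediate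
6 | 5-methylhex-4-enoic acid | CC(C)=CCCC(=O)O | starting material
7 | 2-{[(1S,3R)-2,2-dimethyl-3-(prop-1-en-2-yl)cyclobutyl]methyl}-5-methylhex-4-enoic acid (both C2 epimers) | C=C(C)[C@H]1C[C@@H](CC(CC=C(C)C)C(=O)O)C1(C)C | intermediate
8 | ethoxyacetylene (ethoxyethyne) | CCOC#C | starting material
9 | 2-{[(1S,3R)-2,2-dimethyl-3-(prop-1-en-2-yl)cyclobutyl]methyl}-5-methylhex-4-enoyl chloride | C=C(C)[C@H]1C[C@@H](CC(CC=C(C)C)C(=O)Cl)C1(C)C | intermediate (not isolated)
10 | 2-{[(1S,3R)-2,2-dimethyl-3-(prop-1-en-2-yl)cyclobutyl]methyl}-5-methylhexa-1,4-dien-1-one (dialkylketene) | C=C(C)[C@H]1C[C@@H](CC(CC=C(C)C)=C=O)C1(C)C | intermediate (not isolated)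
11 | 4-{[(1S,3R)-2,2-dimethyl-3-(prop-1-en-2-yl)cyclobutyl]methyl}-3-ethoxy-4-(3-methylbut-2-en-1-yl)cyclobut-2-en-1-one (both C4 epimers) | C=C(C)[C@H]1C[C@@H](CC2(CC=C(C)C)C(=O)C=C2OCC)C1(C)C | intermediate
12 | (4R)-4-benzyl-1,3-oxazolidin-2-one | O=C1N[C@H](Cc2ccccc2)CO1 | starting material
13 | pentanoyl chloride | CCCCC(=O)Cl | starting material
14 | (4R)-4-benzyl-3-pentanoyl-1,3-oxazolidin-2-one | CCCCC(=O)N1[C@H](Cc2ccccc2)COC1=O | intermediate
15 | tert-butyl bromoacetate | CC(C)(C)OC(=O)CBr | starting material
16 | tert-butyl (3S)-3-{[(4R)-4-benzyl-2-oxo-1,3-oxazolidin-3-yl]carbonyl}hexanoate | CCC[C@@H](CC(=O)OC(C)(C)C)C(=O)N1[C@H](Cc2ccccc2)COC1=O | intermediate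
17 | (2S)-2-[2-(tert-butoxy)-2-oxoethyl]pentanoic acid | CCC[C@@H](CC(=O)OC(C)(C)C)C(=O)O | intermediate
18 | 4-tert-butyl 1-methyl (2S)-2-propylbutanedioate | CCC[C@@H](CC(=O)OC(C)(C)C)C(=O)OC | intermediate
19 | lithium (3S)-1,1-dibromo-5-(tert-butoxy)-5-oxo-3-propylpent-1-en-2-olate | CCC[C@@H](CC(=O)OC(C)(C)C)C([O-])=C(Br)Br.[Li+] | intermediate (not isolated)
20 | lithium (3S)-5-(tert-butoxy)-5-oxo-3-propylpent-1-yn-1-olate | CCC[C@@H](CC(=O)OC(C)(C)C)C#C[O-].[Li+] | intermediate (not isolated)
21 | tert-butyl (3S)-3-propyl-5-[tri(propan-2-yl)silyloxy]pent-4-ynoate | CCC[C@@H](CC(=O)OC(C)(C)C)C#CO[Si](C(C)C)(C(C)C)C(C)C | intermediate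
22 | (4S)-4-benzyl-3-propanoyl-1,3-oxazolidin-2-one | CCC(=O)N1[C@@H](Cc2ccccc2)COC1=O | starting material
23 | acetaldehyde | CC=O | starting material
24 | (4S)-4-benzyl-3-[(2S,3R)-3-hydroxy-2-methylbutanoyl]-1,3-oxazolidin-2-one | O[C@H](C)[C@H](C)C(=O)N1[C@@H](Cc2ccccc2)COC1=O | intermediate
25 | (4S)-4-benzyl-3-[(2S,3R)-2-methyl-3-(triethylsilyloxy)butanoyl]-1,3-oxazolidin-2-one | CC[Si](CC)(CC)O[C@H](C)[C@H](C)C(=O)N1[C@@H](Cc2ccccc2)COC1=O | intermediate
26 | (2R,3R)-2-methyl-3-(triethylsilyloxy)butan-1-ol | CC[Si](CC)(CC)O[C@H](C)[C@H](C)CO | intermediate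
27 | (2S,3R)-2-methyl-3-(triethylsilyloxy)butanal | CC[Si](CC)(CC)O[C@H](C)[C@H](C)C=O | intermediate
28 | 4-{[(1S,3R)-2,2-dimethyl-3-(prop-1-en-2-yl)cyclobutyl]methyl}-3-ethoxy-7-methylocta-1,3,6-trien-1-one (vinylketene, both alkene isomers) | C=C(C)[C@H]1C[C@@H](CC(CC=C(C)C)=C(OCC)C=C=O)C1(C)C | intermediate (not isolated)
29 | tert-butyl (3S)-3-{3-(2-{[(1S,3R)-2,2-dimethyl-3-(prop-1-en-2-yl)cyclobutyl]methyl}-1-ethoxy-5-methylhexa-1,4-dien-1-yl)-4-oxo-2-[tri(propan-2-yl)silyloxy]cyclobut-1-en-1-yl}hexanoate (vinylcyclobutenone) | C=C(C)[C@H]1C[C@@H](CC(CC=C(C)C)=C(OCC)C2C(=O)C([C@@H](CCC)CC(=O)OC(C)(C)C)=C2O[Si](C(C)C)(C(C)C)C(C)C)C1(C)C | intermediate (not isolated)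
30 | tert-butyl (3S)-8-{[(1S,3R)-2,2-dimethyl-3-(prop-1-en-2-yl)cyclobutyl]methyl}-7-ethoxy-11-methyl-4-(oxomethylidene)-3-propyl-5-[tri(propan-2-yl)silyloxy]dodeca-5,7,10-trienoate (dienylketene) | C=C(C)[C@H]1C[C@@H](CC(CC=C(C)C)=C(OCC)C=C(O[Si](C(C)C)(C(C)C)C(C)C)C([C@@H](CCC)CC(=O)OC(C)(C)C)=C=O)C1(C)C | intermediate (not isolated)
31 | tert-butyl (3S)-3-[(5R)-5-{[(1S,3R)-2,2-dimethyl-3-(prop-1-en-2-yl)cyclobutyl]methyl}-4-ethoxy-5-(3-methylbut-2-en-1-yl)-6-oxo-2-[tri(propan-2-yl)silyloxy]cyclohexa-1,3-dien-1-yl]hexanoate (ring A dienone: C7 ketone, C5 silyl ether, C8a ethyl ether, C8 R) | C=C(C)[C@H]1C[C@@H](C[C@@]2(CC=C(C)C)C(=O)C([C@@H](CCC)CC(=O)OC(C)(C)C)=C(O[Si](C(C)C)(C(C)C)C(C)C)C=C2OCC)C1(C)C | intermediate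
32 | the 3-iodo derivative of 31 (iodine on C4a) | C=C(C)[C@H]1C[C@@H](C[C@@]2(CC=C(C)C)C(=O)C([C@@H](CCC)CC(=O)OC(C)(C)C)=C(O[Si](C(C)C)(C(C)C)C(C)C)C(I)=C2OCC)C1(C)C | intermediate
33 | the C4a-[(2R,3R)-1-hydroxy-2-methyl-3-(triethylsilyloxy)butyl] derivative of 31 (both carbinol epimers) | C=C(C)[C@H]1C[C@@H](C[C@@]2(CC=C(C)C)C(=O)C([C@@H](CCC)CC(=O)OC(C)(C)C)=C(O[Si](C(C)C)(C(C)C)C(C)C)C(C(O)[C@@H](C)[C@@H](C)O[Si](CC)(CC)CC)=C2OCC)C1(C)C | intermediate
34 | the C4a-[(2S,3R)-2-methyl-3-(triethylsilyloxy)butanoyl] derivative of 31 | C=C(C)[C@H]1C[C@@H](C[C@@]2(CC=C(C)C)C(=O)C([C@@H](CCC)CC(=O)OC(C)(C)C)=C(O[Si](C(C)C)(C(C)C)C(C)C)C(C(=O)[C@@H](C)[C@@H](C)O[Si](CC)(CC)CC)=C2OCC)C1(C)C | intermediate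
35 | tert-butyl (3S)-3-[(5R)-5-{[(1S,3R)-2,2-dimethyl-3-(prop-1-en-2-yl)cyclobutyl]methyl}-4-ethoxy-2-hydroxy-3-[(2S,3R)-3-hydroxy-2-methylbutanoyl]-5-(3-methylbut-2-en-1-yl)-6-oxocyclohexa-1,3-dien-1-yl]hexanoate (hydroxy enol) | C=C(C)[C@H]1C[C@@H](C[C@@]2(CC=C(C)C)C(=O)C([C@@H](CCC)CC(=O)OC(C)(C)C)=C(O)C(C(=O)[C@@H](C)[C@@H](C)O)=C2OCC)C1(C)C | intermediate (not isolated)
36 | tert-butyl (3S)-3-[(2R,3S,8R)-8-{[(1S,3R)-2,2-dimethyl-3-(prop-1-en-2-yl)cyclobutyl]methyl}-5-hydroxy-2,3-dimethyl-8-(3-methylbut-2-en-1-yl)-4,7-dioxo-3,4,7,8-tetrahydro-2H-chromen-6-yl]hexanoate | C=C(C)[C@H]1C[C@@H](C[C@@]2(CC=C(C)C)C(=O)C([C@@H](CCC)CC(=O)OC(C)(C)C)=C(O)C3=C2O[C@H](C)[C@H](C)C3=O)C1(C)C | intermediate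
37 | trimethylsilyl (3S)-3-[(2R,3S,8R)-8-{[(1S,3R)-2,2-dimethyl-3-(prop-1-en-2-yl)cyclobutyl]methyl}-2,3-dimethyl-8-(3-methylbut-2-en-1-yl)-4,7-dioxo-5-(trimethylsilyloxy)-3,4,7,8-tetrahydro-2H-chromen-6-yl]hexanoate | C=C(C)[C@H]1C[C@@H](C[C@@]2(CC=C(C)C)C(=O)C([C@@H](CCC)CC(=O)O[Si](C)(C)C)=C(O[Si](C)(C)C)C3=C2O[C@H](C)[C@H](C)C3=O)C1(C)C | intermediate (not isolated)
38 | (3S)-3-[(2R,3S,8R)-8-{[(1S,3R)-2,2-dimethyl-3-(prop-1-en-2-yl)cyclobutyl]methyl}-5-hydroxy-2,3-dimethyl-8-(3-methylbut-2-en-1-yl)-4,7-dioxo-3,4,7,8-tetrahydro-2H-chromen-6-yl]hexanoic acid (CNP0364345.1) | C=C(C)[C@H]1C[C@@H](C[C@@]2(CC=C(C)C)C(=O)C([C@@H](CCC)CC(=O)O)=C(O)C3=C2O[C@H](C)[C@H](C)C3=O)C1(C)C | target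

## Step count and risk

Total step count: 21. Longest linear sequence: 12 steps (steps 1 to 6, then 16 to 21). The ynol ether branch (steps 7 to 11) and the aldehyde branch (steps 12 to 15) are convergent.

Steps least certain to work:

**Step 16 (key step).** The most likely failure is poor facial discrimination in the 6π closure of 30, so that the two C8 epimers form in comparable amounts. A second failure is that vinylketene 28 is lost by reclosure or a 1,5-hydrogen shift from an allylic CH2 before 21 traps it. Fallback: treat C8 as a recycling problem, not a selectivity problem. The unwanted epimer, tert-butyl (3S)-3-[(5S)-…]hexanoate F1, which forms from 11 and 21 alongside 31, is separated and irradiated (about 365 nm, toluene, rt, no nucleophile). The known photochemical ring opening of cyclohexa-2,4-dienones returns it to dienylketene 30, which recloses thermally to 31 and F1. Repeating the cycle funnels material into 31, where the route is rejoined.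

**Step 17.** The most likely failure is wrong site selectivity: ipso attack of iodine at the more electron-rich C6 with loss of the silyl group, or iodonium formation at the prenyl group with closure onto O7. Fallback: introduce the halogen before ring A exists. Cyclobutenone 11 is iodinated at C2, the α-position of its vinylogous ester (N-iodosuccinimide, MeCN), to give 4-{[(1S,3R)-2,2-dimethyl-3-(prop-1-en-2-yl)cyclobutyl]methyl}-3-ethoxy-2-iodo-4-(3-methylbut-2-en-1-yl)cyclobut-2-en-1-one F2. Annulation of F2 with 21 under the conditions of step 16 then places iodine on C4a unambiguously, and the route is rejoined at 32.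

**Step 11.** The most likely failure is loss of chemoselectivity under the strongly basic, organolithium-rich conditions: attack on the tert-butyl ester, or silylation of its enolate, instead of clean ynolate formation. Fallback: make the ynolate by oxidation of an acetylide instead of ester homologation. Imide 16 is reduced (LiBH4) to tert-butyl (3S)-3-(hydroxymethyl)hexanoate F3 and oxidized (Dess–Martin periodinane) to tert-butyl (3S)-3-formylhexanoate F4. F4 is converted with the Ohira–Bestmann reagent (K2CO3, MeOH) into tert-butyl (3S)-3-ethynylhexanoate F5. Its lithium acetylide (LiN(SiMe3)2, THF, −78 °C) is oxidized with lithium tert-butyl peroxide and trapped with iPr3SiOTf, which rejoins the route at 21.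

**Step 21.** The most likely failure is enolization of the C4 ketone toward C3 under the silyl triflate and base (a C3=C4 silyl enol ether), which would erode the cis C2/C3 relationship on hydrolysis; Lewis-acid attack on the alkenes is a lesser concern. Fallback: exchange the ester while no enolizable ketone is present. Dienone 31 is treated with iPr3SiOTf and 2,6-lutidine to give the triisopropylsilyl ester F6. F6 is carried through the chemistry of steps 17 to 19: iodide F7, carbinol F8 and ketone F9. Finally HF·pyridine and then PPTS remove all three silyl groups and close ring C in one operation, which rejoins the route at 38.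

**Step 18.** The most likely failure is slow coupling of the doubly flanked alkenyl iodide, with competing protodeiodination back to 31. Fallback: change the metal. Iodine–magnesium exchange on 32 with iPrMgCl·LiCl at −40 °C, followed by addition of 27, gives the same carbinol 33 with no new intermediates.

## Further compounds

F1 | step 16 | tert-butyl (3S)-3-[(5S)-5-{[(1S,3R)-2,2-dimethyl-3-(prop-1-en-2-yl)cyclobutyl]methyl}-4-ethoxy-5-(3-methylbut-2-en-1-yl)-6-oxo-2-[tri(propan-2-yl)silyloxy]cyclohexa-1,3-dien-1-yl]hexanoate (C8 epimer of 31) | C=C(C)[C@H]1C[C@@H](C[C@]2(CC=C(C)C)C(=O)C([C@@H](CCC)CC(=O)OC(C)(C)C)=C(O[Si](C(C)C)(C(C)C)C(C)C)C=C2OCC)C1(C)C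
F2 | step 17 | 4-{[(1S,3R)-2,2-dimethyl-3-(prop-1-en-2-yl)cyclobutyl]methyl}-3-ethoxy-2-iodo-4-(3-methylbut-2-en-1-yl)cyclobut-2-en-1-one (both C4 epimers) | C=C(C)[C@H]1C[C@@H](CC2(CC=C(C)C)C(=O)C(I)=C2OCC)C1(C)C
F3 | step 11 | tert-butyl (3S)-3-(hydroxymethyl)hexanoate | CCC[C@@H](CC(=O)OC(C)(C)C)CO
F4 | step 11 | tert-butyl (3S)-3-formylhexanoate | CCC[C@@H](CC(=O)OC(C)(C)C)C=O
F5 | step 11 | tert-butyl (3S)-3-ethynylhexanoate | CCC[C@@H](CC(=O)OC(C)(C)C)C#C
F6 | step 21 | tri(propan-2-yl)silyl ester analogue of 31 | C=C(C)[C@H]1C[C@@H](C[C@@]2(CC=C(C)C)C(=O)C([C@@H](CCC)CC(=O)O[Si](C(C)C)(C(C)C)C(C)C)=C(O[Si](C(C)C)(C(C)C)C(C)C)C=C2OCC)C1(C)C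
F7 | step 21 | tri(propan-2-yl)silyl ester analogue of 32 | C=C(C)[C@H]1C[C@@H](C[C@@]2(CC=C(C)C)C(=O)C([C@@H](CCC)CC(=O)O[Si](C(C)C)(C(C)C)C(C)C)=C(O[Si](C(C)C)(C(C)C)C(C)C)C(I)=C2OCC)C1(C)C
F8 | step 21 | tri(propan-2-yl)silyl ester analogue of 33 (both carbinol epimers) | C=C(C)[C@H]1C[C@@H](C[C@@]2(CC=C(C)C)C(=O)C([C@@H](CCC)CC(=O)O[Si](C(C)C)(C(C)C)C(C)C)=C(O[Si](C(C)C)(C(C)C)C(C)C)C(C(O)[C@@H](C)[C@@H](C)O[Si](CC)(CC)CC)=C2OCC)C1(C)C
F9 | step 21 | tri(propan-2-yl)silyl ester analogue of 34 | C=C(C)[C@H]1C[C@@H](C[C@@]2(CC=C(C)C)C(=O)C([C@@H](CCC)CC(=O)O[Si](C(C)C)(C(C)C)C(C)C)=C(O[Si](C(C)C)(C(C)C)C(C)C)C(C(=O)[C@@H](C)[C@@H](C)O[Si](CC)(CC)CC)=C2OCC)C1(C)C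
F0 | step 18 | none | none
A1 | alternative 1 | (3R)-3-[(tert-butyldiphenylsilyloxy)methyl]-2,2-dimethylcyclobutan-1-one | O=C1C[C@@H](CO[Si](c2ccccc2)(c2ccccc2)C(C)(C)C)C1(C)C
A2 | alternative 1 | 1-(trans-2,5-dimethylpyrrolidin-1-yl)-2-methylpropan-1-one (one enantiomer; pyrrolidine stereochemistry not shown) | CC(C)C(=O)N1C(C)CCC1C
A3 | alternative 1 | tert-butyl(diphenyl)(prop-2-en-1-yloxy)silane | C=CCO[Si](c1ccccc1)(c1ccccc1)C(C)(C)C
A4 | alternative 2 | cis-[(1R,3R)-2,2-dimethyl-3-(prop-1-en-2-yl)cyclobutyl]methyl acetate | C=C(C)[C@H]1C[C@@H](COC(C)=O)C1(C)C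
A5 | alternative 2 | (R)-lavandulyl acetate, (2R)-5-methyl-2-(prop-1-en-2-yl)hex-4-en-1-yl acetate | CC(C)=CC[C@@H](COC(C)=O)C(C)=C
A6 | alternative 3 | methyl 2-{[(1S,3R)-2,2-dimethyl-3-(prop-1-en-2-yl)cyclobutyl]methyl}-2-(cis-2,3-dimethyl-4-oxo-3,4-dihydro-2H-pyran-6-yl)-5-methylhex-4-enoate | C=C(C)[C@H]1C[C@@H](C[C@@](C2=CC(=O)[C@@H](C)[C@@H](C)O2)(CC=C(C)C)C(=O)OC)C1(C)C
A7 | alternative 3 | methyl 2-{[(1S,3R)-2,2-dimethyl-3-(prop-1-en-2-yl)cyclobutyl]methyl}-2-[1-methoxy-3-(trimethylsilyloxy)penta-1,3-dien-1-yl]-5-methylhex-4-enoate | C=C(C)[C@H]1C[C@@H](C[C@@](C(OC)=CC(O[Si](C)(C)C)=CC)(CC=C(C)C)C(=O)OC)C1(C)C
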